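## The problem

The target, compound 32, is a heptaphenol made of two trans-2,3-diaryl-2,3-dihydrobenzofurans joined by one bond: C3 of dihydrobenzofuran 1 (O1, C2, C3, C3a to C7a; benzo ring = ring A) is bonded to C5' of dihydrobenzofuran 2 (primed locants; benzo ring = ring B). Ring A carries a hydroxyl at C6 and a cis-4-hydroxystyryl group at C4, directly beside the crowded C3 junction; ring B carries its hydroxyl at C7', ortho to the ring oxygen, and is linked through C5', para to that oxygen. There are four stereocentres in two pairs, (2S,3S) in dihydrobenzofuran 1 and (2R,3R) in dihydrobenzofuran 2. In each pair the trans arrangement is the stable one, so C2 can direct C3 and C2' can direct C3', but the pairs are insulated from each other by ring B and need two separate acts of absolute stereocontrol of opposite spatial sense. The cis-stilbene will not survive light, acid, radicals or unselective hydrogenation, and acid would also drive the styryl cation into ring B. The benzylic C2–O1 and C2'–O1' bonds lie para to phenol oxygens, so they ionise under acid and can open through a quinone methide under hot base; with seven phenols, the deprotection has to be planned from the start. The feature that opens the route is the array O1'–C2'(aryl)–C3'–C3a': it is what a flavanone (O1–C2(aryl)–C3–C4(=O)–C4a) becomes when the ring B carbon C4a shifts from C4 to C3, leaving the old carbonyl carbon on C3' as a carboxyl group exactly where the 3,5-dihydroxyphenyl ring must stand. Dihydrobenzofuran 1 contains the same array (O1–C2–C3–C3a) with ring B in the place of the carboxyl group, so one reaction type can serve both halves.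

## Retrosynthesis

**32 to 31 to 30.** No skeletal bond is cut. The two aryl mesylates and the aryl silyl ether of 31 are removed by aqueous base to give 32, and the cis double bond of 31 is traced back to diarylalkyne 30. Syn addition of hydrogen to an alkyne fixes the Z geometry, which an olefination of a ring A aldehyde would not do reliably. The olefin then exists only in the last two steps. The forward reactions must stop at the alkene and must not be acidic.

**30 to 28 + 29.** The C4–C(sp) bond is cut, giving aryl triflate 28 and terminal alkyne 29 (Sonogashira coupling). Bringing in the two-carbon unit earlier would expose an alkyne to the iodine oxidant and to the radical couplings. A triflate can be carried from a chromone C5 hydroxyl, the one ring A oxygen that is distinguishable early. The forward reaction has to achieve oxidative addition next to the crowded C3 substituent in the presence of free phenols.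

**28 to 27.** Again no skeletal bond: the four methyl ethers of 27 are cleaved by a Lewis acid. This is placed here because neither alkene nor alkyne is present, and because both C2 aryl rings still carry sulfonate groups that keep the benzylic C–O bonds from ionising.

**27 to 26 + 17.** The C3–C5' bond is cut, the only bond between the halves. It gives two fragments of like size, each holding one stereocentre pair. Cutting inside dihydrobenzofuran 1 instead (C2–O1 or C3–C3a) would mean building ring A linearly on the finished dihydrobenzofuran 2. In the forward sense a C3 radical, released from redox-active ester 26 by decarboxylation, is joined to aryl bromide 17 by nickel catalysis. The C2 aryl group must send ring B to the trans face, and the catalyst must choose the bromide over the triflate and the mesylates.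

**17 to 13 + 14 (through 16), 13 to 12 to 11.** The C3'–aryl bond is cut in the same way. The 3,5-dioxygenated ring cannot be introduced by electrophilic substitution, so it comes as zinc reagent 16, made from bromide 14, and meets the C3' radical from ester 13. The coupling must leave the C5' bromine untouched, which speaks for iron and against nickel. Ester 13 comes from acid 12 and methyl ester 11.

**11 to 7 + 8.** This is the key cut: the C3'–C3a' bond, and with it the five-membered ring. Reconnecting C3a' to the carboxyl carbon gives flavanone 7, a flat bicyclic ketone with a single stereocentre. Closing the ring by C–O bond formation or by carbene C–H insertion would instead need both centres set on an open chain or a separate epimerisation. The forward reaction, an oxidative 1,2-aryl shift in orthoformate 8, must make ring B migrate and not the C2 aryl group, and must leave C2 untouched.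

**7 to 6 + 2, 6 to 4 to 3, 2 to 1.** The C2–aryl bond is cut: enantioselective conjugate addition of boronic acid 2 to chromone 6 sets the only stereocentre that has to be bought for this half. Chromone 6 comes from acetophenone 4, and the bromine of 4 is introduced first, para to the hydroxyl of 3. Boronic acid 2 is 1 mesylated in advance, so no 4'-hydroxyflavanone, the flavanone type most prone to racemise, is ever formed.

**26 to 25 to 24 to 21 + 8, 21 to 20 + 2, 20 to 19 to 18.** The other half is cut in the same three places, with the enantiomeric ligand in the conjugate addition. In chromone 18 the C5 hydroxyl is hydrogen-bonded to the carbonyl, which allows the C7 oxygen to be methylated alone (19). The C5 oxygen is then turned into the triflate (20) that later becomes the styryl position.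

## Roads not taken

**Alternative 1:** conjunctive coupling across the C2–C3 alkene of dihydrobenzofuran 1.
- Cut: the C3–C5' bond and the C2–aryl bond in one operation.
- Forward: 4-methoxyphenyllithium A4 adds to boron of the ring A E-alkenylboronate A2. A palladium catalyst with a chiral ferrocenyl bisphosphine couples the ate complex with the ring B triflate A3. Ring B goes to C3 and the anisyl group shifts from boron to C2, giving boronate A1. Oxidation of the C–B bond, loss of the methoxymethyl group and ring closure with inversion would follow.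
- Merits: it is the most convergent way to dihydrobenzofuran 1, sets both of its stereocentres in one catalyst-controlled step, and needs no carboxyl detour at C3. For that half it is clearly shorter than the chosen plan.
- Weak points: this coupling is best established for unsubstituted vinyl boronates. A2 is β-substituted by an aryl ring with two ortho substituents, and the electrophile A3 is a whole dihydrobenzofuran, so both reactivity and selectivity are uncertain. The C2 carbinol from A1 is benzylic and para to a methoxy group, so it tends to ionise on activation and the planned inversion cannot be relied on. The aryl chloride must still be turned into the cis-styryl group, and every phenol is a methyl ether.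
- Comparison: A3 must still be made, by chemistry like steps 2 to 8. Against the shorter count, the chosen plan offers stereodefining steps (conjugate addition to a chromone, ring contraction, trans-selective radical arylation) that each have a close counterpart on the same substrate class, and it uses them for both halves.

**Alternative 2:** gold-catalysed furan–yne benzannulation that builds ring B.
- Cut: ring B itself (C3a'–C7a' and C6'–C7'), with the dihydrofuran ring formed in the same event.
- Forward: a cationic gold catalyst activates the terminal ynol ether of furan A6. Furan C2 attacks the oxygen-bearing alkyne carbon, the furan opens and recloses on the alkyne terminus, and the furan oxygen ends as the C7' hydroxyl of phenol A5.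
- Merits: A5 has the C7' hydroxyl free and distinct from every other oxygen, and the C5' bromine in place. Ring B is assembled under neutral catalytic conditions with its regiochemistry fixed by connectivity. In this respect it is better than the chosen plan, which carries a methyl ether at C7'.
- Weak points: A6 must already hold both C2' and C3' on an open chain, so the stereochemical problem is moved, not solved. A terminal ynol ether of a secondary benzylic alcohol is fragile, and its C–O bond, para to a methoxy group, is liable to ionise at a Lewis-acidic metal. The phenol synthesis is known for carbon- or heteroatom-tethered alkynes, not for ynol ethers.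
- Comparison: A5 is the counterpart of bromide 17. The chosen plan reaches 17 from 3 in seven steps, with the absolute configuration from one catalytic step and the relative configuration from a rigid ring. The extra demethylation at C7' costs nothing, because step 16 is needed for ring A and the resorcinol ring anyway.

**Alternative 3:** intramolecular Alder–Rickert reaction that builds ring A.
- Cut: ring A (C7a–C3a and C5–C4), with the dihydrofuran ring of dihydrobenzofuran 1 closing in the same step.
- Forward: on heating, the 1-alkoxy-3-silyloxy diene of A8 adds to the tethered alkyne. The bicyclic adduct then loses its two-carbon bridge to give arene A7, which carries a silyloxy group at C6 and a diethoxymethyl group at C4.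
- Merits: ring A is made with all substituents placed regiospecifically. Its oxygen appears as a silyl ether and its C4 carbon as a masked aldehyde, so neither a triflate nor a ring A methyl ether is needed. Here it is better than the chosen plan.
- Weak points: A8 needs C2 and C3 set on an open chain, with C3 propargylic and benzylic and therefore easily epimerised or eliminated. The alkyne is not activated, so the cycloaddition needs high temperature, at which the benzylic dienyl ether can fragment. The aldehyde from A7 would give the cis-styryl group only through an unselective olefination or a longer alkyne detour.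
- Comparison: the chosen plan pays with steps 9, 10 and 16 for ring A. In return both stereocentres come from a rigid ring and a catalytic step, and two halves of equal size are joined late instead of ring A being built linearly on the finished dihydrobenzofuran 2.

Key step: step 5

Assumption: (S)-t-BuPyOx [(S)-4-tert-butyl-2-(pyridin-2-yl)-4,5-dihydrooxazole] is taken to deliver the aryl group to the chromone face that gives the (2R)-flavanone, the same facial sense as with 3-substituted cyclohexenones; if the sense proved opposite, the two ligand enantiomers would be exchanged between steps 4 and 11 with no other change.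

## Route

Step 1
Reactants: 1 4-hydroxyphenylboronic acid
Product: 2 {4-[(methylsulfonyl)oxy]phenyl}boronic acid
Conditions: MsCl (2.2 equiv), Et3N, THF, 0 °C; aq. NH4Cl work-up
Reagents that add atoms: methanesulfonyl chloride, CS(=O)(=O)Cl
Why: O-sulfonylation of a phenol; the phenoxide is far more nucleophilic than the B–OH groups and any boron mesylate is hydrolysed on work-up, so the boronic acid (used as its acid/boroxine mixture) is returned carrying the electron-withdrawing, acid-stable group that both ring contractions need.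

Step 2
Reactants: 3 1-(2-hydroxy-3-methoxyphenyl)ethanone
Product: 4 1-(5-bromo-2-hydroxy-3-methoxyphenyl)ethanone
Conditions: NBS, MeCN, 0 °C to rt
Reagents that add atoms: N-bromosuccinimide, O=C1CCC(=O)N1Br
Why: Electrophilic aromatic bromination; the hydroxyl is the strongest director and its only free ortho or para position is C5, para to it.

Step 3
Reactants: 4 1-(5-bromo-2-hydroxy-3-methoxyphenyl)ethanone
Product: 6 6-bromo-8-methoxy-4H-chromen-4-one, via enaminone 5 (not isolated)
Conditions: Me2NCH(OMe)2, PhMe, 100 °C; then conc. HCl, CH2Cl2, 40 °C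
Reagents that add atoms: N,N-dimethylformamide dimethyl acetal, COC(OC)N(C)C
Why: Enaminone route to chromones; condensation at the acetyl methyl group gives 5, and acid then promotes intramolecular conjugate addition of the phenol and loss of dimethylamine.

Step 4
Reactants: 6 6-bromo-8-methoxy-4H-chromen-4-one; 2 {4-[(methylsulfonyl)oxy]phenyl}boronic acid
Product: 7 4-[(2R)-6-bromo-8-methoxy-4-oxo-3,4-dihydro-2H-chromen-2-yl]phenyl methanesulfonate
Conditions: Pd(OCOCF3)2 (5 mol%), (S)-t-BuPyOx (6 mol%), NH4PF6 (30 mol%), H2O (5 equiv), ClCH2CH2Cl, 60 °C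
Reagents that add atoms: none
Why: Enantioselective conjugate addition of an arylboronic acid to a chromone with a cationic divalent palladium–pyridine-oxazoline catalyst; the aryl–palladium species adds to C2 on the face left open by the tert-butyl group and the palladium enolate is protonated, which sets C2 (the later C2'); palladium stays divalent, so the aryl bromide and the aryl mesylate are not touched.

Step 5
Reactants: 7 4-[(2R)-6-bromo-8-methoxy-4-oxo-3,4-dihydro-2H-chromen-2-yl]phenyl methanesulfonate; 8 trimethyl orthoformate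
Product: 11 methyl (2R,3R)-5-bromo-7-methoxy-2-{4-[(methylsulfonyl)oxy]phenyl}-2,3-dihydro-1-benzofuran-3-carboxylate, via enol ether 9 (not isolated), via iodanyl ketal 10 (not isolated)
Conditions: PhI(OAc)2 (1.2 equiv), conc. H2SO4 (0.5 equiv), HC(OMe)3, 0 °C to rt
Reagents that add atoms: none
Why: Oxidative ring contraction of a flavanone by a trivalent iodine reagent, the known conversion of flavanones into methyl trans-2-aryl-2,3-dihydrobenzofuran-3-carboxylates with PhI(OAc)2 or Tl(NO3)3 in acidic orthoformate. Acid and orthoformate turn ketone 7 into enol ether 9, which attacks the activated iodane at C3 on the face anti to the C2 aryl group; methanol adds at C4 to give the 2,3-trans iodanyl ketal 10 with both substituents equatorial. The C4–C4a bond is then antiperiplanar to the C3–I bond, so ring B shifts from C4 to C3 as iodobenzene leaves (new C3'–C3a' bond) and the dimethoxycarbenium ion at the old C4 collapses to the methyl ester. The dihydrofuran ring is thus formed by contraction of the pyranone ring from six to five members with C4 excised, not by a cyclisation. The new stereocentre C3' is controlled by C2': the shift inverts C3 of the trans iodane and places the ester trans to the aryl group, which is also the thermodynamically preferred arrangement. C2 is neither ionised nor deprotonated, so the configuration from step 4 becomes that of C2'. The step needs ring B to migrate in preference to the C2 aryl group (which would lead to an isoflavone) and in preference to simple dehydrogenation; the ring oxygen ortho to C4a raises the migratory aptitude of ring B, and the mesyloxy group makes the C2 aryl ring a poor migrating group and keeps the C2–O1 bond from ionising.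

Step 6
Reactants: 11 methyl (2R,3R)-5-bromo-7-methoxy-2-{4-[(methylsulfonyl)oxy]phenyl}-2,3-dihydro-1-benzofuran-3-carboxylate
Product: 12 (2R,3R)-5-bromo-7-methoxy-2-{4-[(methylsulfonyl)oxy]phenyl}-2,3-dihydro-1-benzofuran-3-carboxylic acid
Conditions: Me3SnOH (5 equiv), ClCH2CH2Cl, 80 °C; then 1 M HCl wash
Reagents that add atoms: trimethyltin hydroxide, C[Sn](C)(C)O
Why: Mild methyl ester hydrolysis with trimethyltin hydroxide; the nearly neutral conditions spare the aryl mesylate, and the trans acid is the stable epimer, so C3' is not at risk.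

Step 7
Reactants: 12 (2R,3R)-5-bromo-7-methoxy-2-{4-[(methylsulfonyl)oxy]phenyl}-2,3-dihydro-1-benzofuran-3-carboxylic acid
Product: 13 1,3-dioxoisoindolin-2-yl (2R,3R)-5-bromo-7-methoxy-2-{4-[(methylsulfonyl)oxy]phenyl}-2,3-dihydro-1-benzofuran-3-carboxylate
Conditions: N-hydroxyphthalimide, i-PrN=C=N-i-Pr, DMAP (10 mol%), CH2Cl2, rt
Reagents that add atoms: N-hydroxyphthalimide, O=C1c2ccccc2C(=O)N1O
Why: Carbodiimide esterification to the redox-active N-hydroxyphthalimide ester, the standard activation of a carboxylic acid for decarboxylative cross-coupling.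

Step 8
Reactants: 13 1,3-dioxoisoindolin-2-yl (2R,3R)-5-bromo-7-methoxy-2-{4-[(methylsulfonyl)oxy]phenyl}-2,3-dihydro-1-benzofuran-3-carboxylate; 14 1-bromo-3,5-dimethoxybenzene
Product: 17 4-[(2R,3R)-5-bromo-3-(3,5-dimethoxyphenyl)-7-methoxy-2,3-dihydro-1-benzofuran-2-yl]phenyl methanesulfonate, via arylmagnesium bromide 15 (not isolated), via diarylzinc 16 (not isolated)
Conditions: 14, Mg, THF, rt; ZnCl2 (0.5 equiv), 0 °C to rt; then 13, Fe(acac)3 (10 mol%), 1,2-bis(diphenylphosphino)benzene (12 mol%), THF/PhMe, rt
Reagents that add atoms: none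
Why: Iron-catalysed decarboxylative arylation of a redox-active ester with a diarylzinc reagent (Negishi-type radical cross-coupling); single-electron reduction of 13 releases CO2 and a benzylic C3' radical, which is arylated on the face anti to the C2' aryl group, so the 3,5-dimethoxyphenyl ring ends trans to it (substrate control); iron is chosen over nickel because iron–phosphine catalysts of this kind do not insert into aryl bromides or aryl sulfonates, so the C5' bromine needed in step 15 is kept.

Step 9
Reactants: 18 5,7-dihydroxy-4H-chromen-4-one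
Product: 19 5-hydroxy-7-methoxy-4H-chromen-4-one
Conditions: MeI (1.05 equiv), K2CO3, acetone, 50 °C
Reagents that add atoms: iodomethane, CI
Why: Selective Williamson O-methylation; the C7 hydroxyl is the more acidic one (para to the carbonyl), whereas the C5 hydroxyl is held in a hydrogen bond to the carbonyl oxygen and does not react with one equivalent of electrophile.

Step 10
Reactants: 19 5-hydroxy-7-methoxy-4H-chromen-4-one
Product: 20 7-methoxy-4-oxo-4H-chromen-5-yl trifluoromethanesulfonate
Conditions: Tf2O, pyridine, CH2Cl2, 0 °C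
Reagents that add atoms: trifluoromethanesulfonic anhydride, O=S(=O)(OS(=O)(=O)C(F)(F)F)C(F)(F)F
Why: Triflation of a chelated phenol; this fixes the future styryl position while the carbonyl still distinguishes the C5 oxygen, and makes the chromone a better conjugate acceptor.

Step 11
Reactants: 20 7-methoxy-4-oxo-4H-chromen-5-yl trifluoromethanesulfonate; 2 {4-[(methylsulfonyl)oxy]phenyl}boronic acid
Product: 21 (2S)-7-methoxy-2-{4-[(methylsulfonyl)oxy]phenyl}-4-oxo-3,4-dihydro-2H-chromen-5-yl trifluoromethanesulfonate
Conditions: Pd(OCOCF3)2 (5 mol%), (R)-t-BuPyOx (6 mol%), NH4PF6 (30 mol%), H2O (5 equiv), ClCH2CH2Cl, 60 °C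
Reagents that add atoms: none
Why: The same enantioselective conjugate addition as in step 4 with the enantiomeric ligand, which sets C2 with the opposite spatial sense; the nitrogen-ligated divalent palladium catalyst does not add oxidatively to the aryl triflate.

Step 12
Reactants: 21 (2S)-7-methoxy-2-{4-[(methylsulfonyl)oxy]phenyl}-4-oxo-3,4-dihydro-2H-chromen-5-yl trifluoromethanesulfonate; 8 trimethyl orthoformate
Product: 24 methyl (2S,3S)-6-methoxy-2-{4-[(methylsulfonyl)oxy]phenyl}-4-{[(trifluoromethyl)sulfonyl]oxy}-2,3-dihydro-1-benzofuran-3-carboxylate, via enol ether 22 (not isolated), via iodanyl ketal 23 (not isolated)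
Conditions: PhI(OAc)2 (1.2 equiv), conc. H2SO4 (0.5 equiv), HC(OMe)3, 0 °C to rt
Reagents that add atoms: none
Why: The same oxidative flavanone ring contraction as in step 5; ring A migrates from C4 to C3 (its migrating carbon has the ring oxygen ortho and the methoxy group para, which outweighs the ortho triflate), C2 is untouched, and the ester is set trans to the C2 aryl group by the anti shift in the trans iodanyl ketal 23.

Step 13
Reactants: 24 methyl (2S,3S)-6-methoxy-2-{4-[(methylsulfonyl)oxy]phenyl}-4-{[(trifluoromethyl)sulfonyl]oxy}-2,3-dihydro-1-benzofuran-3-carboxylate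
Product: 25 (2S,3S)-6-methoxy-2-{4-[(methylsulfonyl)oxy]phenyl}-4-{[(trifluoromethyl)sulfonyl]oxy}-2,3-dihydro-1-benzofuran-3-carboxylic acid
Conditions: Me3SnOH (5 equiv), ClCH2CH2Cl, 80 °C; then 1 M HCl wash
Reagents that add atoms: trimethyltin hydroxide, C[Sn](C)(C)O
Why: Trimethyltin hydroxide ester hydrolysis; free hydroxide would attack the aryl triflate, whereas this reagent cleaves only the methyl ester.

Step 14
Reactants: 25 (2S,3S)-6-methoxy-2-{4-[(methylsulfonyl)oxy]phenyl}-4-{[(trifluoromethyl)sulfonyl]oxy}-2,3-dihydro-1-benzofuran-3-carboxylic acid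
Product: 26 1,3-dioxoisoindolin-2-yl (2S,3S)-6-methoxy-2-{4-[(methylsulfonyl)oxy]phenyl}-4-{[(trifluoromethyl)sulfonyl]oxy}-2,3-dihydro-1-benzofuran-3-carboxylate
Conditions: N-hydroxyphthalimide, i-PrN=C=N-i-Pr, DMAP (10 mol%), CH2Cl2, rt
Reagents that add atoms: N-hydroxyphthalimide, O=C1c2ccccc2C(=O)N1O
Why: Carbodiimide esterification to the redox-active ester, as in step 7.

Step 15
Reactants: 26 1,3-dioxoisoindolin-2-yl (2S,3S)-6-methoxy-2-{4-[(methylsulfonyl)oxy]phenyl}-4-{[(trifluoromethyl)sulfonyl]oxy}-2,3-dihydro-1-benzofuran-3-carboxylate; 17 4-[(2R,3R)-5-bromo-3-(3,5-dimethoxyphenyl)-7-methoxy-2,3-dihydro-1-benzofuran-2-yl]phenyl methanesulfonate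
Product: 27 4-[(2R,3R)-3-(3,5-dimethoxyphenyl)-7-methoxy-5-[(2S,3S)-6-methoxy-2-{4-[(methylsulfonyl)oxy]phenyl}-4-{[(trifluoromethyl)sulfonyl]oxy}-2,3-dihydro-1-benzofuran-3-yl]-2,3-dihydro-1-benzofuran-2-yl]phenyl methanesulfonate
Conditions: NiBr2(dme) (10 mol%), 4,4'-di-tert-butyl-2,2'-bipyridine (12 mol%), Zn dust (2.5 equiv), MeCONMe2, 35 °C
Reagents that add atoms: none
Why: Nickel-catalysed reductive (cross-electrophile) decarboxylative arylation of an N-hydroxyphthalimide ester with an aryl bromide; zerovalent nickel–bipyridine adds oxidatively to the C–Br bond of 17 in preference to the aryl triflate and the aryl mesylates, the C3 radical formed by reduction of 26 is captured by the aryl–nickel species on the face anti to the C2 aryl group, and reductive elimination forms the C3–C5' bond with the 2,3-trans relation.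

Step 16
Reactants: 27 the coupled tetramethyl ether named in step 15
Product: 28 4-[(2R,3R)-3-(3,5-dihydroxyphenyl)-7-hydroxy-5-[(2S,3S)-6-hydroxy-2-{4-[(methylsulfonyl)oxy]phenyl}-4-{[(trifluoromethyl)sulfonyl]oxy}-2,3-dihydro-1-benzofuran-3-yl]-2,3-dihydro-1-benzofuran-2-yl]phenyl methanesulfonate
Conditions: BBr3 (10 equiv), CH2Cl2, −78 to 0 °C; MeOH, then H2O
Reagents that add atoms: none
Why: Lewis-acid cleavage of aryl methyl ethers with BBr3; the aryl triflate and mesylates are inert, the mesyloxy groups keep both C2 aryl rings electron-poor so that the benzylic C–O bonds of the dihydrofuran rings do not ionise, and no alkene or alkyne is yet present.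

Step 17
Reactants: 28 the tetraphenol triflate named in step 16; 29 tert-butyl(4-ethynylphenoxy)dimethylsilane
Product: 30 4-[(2R,3R)-5-[(2S,3S)-4-{[4-(tert-butyldimethylsilyloxy)phenyl]ethynyl}-6-hydroxy-2-{4-[(methylsulfonyl)oxy]phenyl}-2,3-dihydro-1-benzofuran-3-yl]-3-(3,5-dihydroxyphenyl)-7-hydroxy-2,3-dihydro-1-benzofuran-2-yl]phenyl methanesulfonate
Conditions: Pd(PPh3)2Cl2 (5 mol%), CuI (10 mol%), Et3N, DMF, 70 °C
Reagents that add atoms: none
Why: Sonogashira coupling of an aryl triflate with a terminal alkyne; free phenols are tolerated under amine base, and the linear alkyne is the least demanding partner for a triflate flanked by the C3 aryl substituent.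

Step 18
Reactants: 30 the diarylalkyne named in step 17
Product: 31 4-[(2R,3R)-5-[(2S,3S)-4-{(Z)-2-[4-(tert-butyldimethylsilyloxy)phenyl]ethenyl}-6-hydroxy-2-{4-[(methylsulfonyl)oxy]phenyl}-2,3-dihydro-1-benzofuran-3-yl]-3-(3,5-dihydroxyphenyl)-7-hydroxy-2,3-dihydro-1-benzofuran-2-yl]phenyl methanesulfonate
Conditions: H2 (1 atm), 5% Pd/CaCO3 poisoned with Pb(OAc)2, quinoline, EtOAc, rt
Reagents that add atoms: none
Why: Semi-hydrogenation of a diarylalkyne over lead-poisoned palladium; syn delivery of H2 on the catalyst surface gives the Z-alkene, and the sulfonates, the silyl ether and the benzylic C–O bonds are untouched under these neutral conditions.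

Step 19
Reactants: 31 the cis-stilbene named in step 18
Product: 32 4-[(Z)-2-{(2S,3S)-3-[(2R,3R)-3-(3,5-dihydroxyphenyl)-7-hydroxy-2-(4-hydroxyphenyl)-2,3-dihydro-1-benzofuran-5-yl]-6-hydroxy-2-(4-hydroxyphenyl)-2,3-dihydro-1-benzofuran-4-yl}ethenyl]phenol
Conditions: NaOH (2 M), MeOH/H2O (degassed, argon), 50 °C; then 1 M HCl, 0 °C
Reagents that add atoms: none
Why: Base hydrolysis of the two aryl methanesulfonates and of the aryl silyl ether; the cis-stilbene is not base-sensitive, any reversible opening of a dihydrofuran ring through the quinone methide recloses to the favoured 2,3-trans isomer so the stereocentres are not at risk, and exclusion of air protects the polyphenoxide.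

## Compound list

1 | 4-hydroxyphenylboronic acid | OB(O)c1ccc(O)cc1 | starting material
2 | {4-[(methylsulfonyl)oxy]phenyl}boronic acid | CS(=O)(=O)Oc1ccc(B(O)O)cc1 | intermediate
3 | 1-(2-hydroxy-3-methoxyphenyl)ethanone | CC(=O)c1cccc(OC)c1O | starting material
4 | 1-(5-bromo-2-hydroxy-3-methoxyphenyl)ethanone | CC(=O)c1cc(Br)cc(OC)c1O | intermediate
5 | (E)-1-(5-bromo-2-hydroxy-3-methoxyphenyl)-3-(dimethylamino)prop-2-en-1-one | CN(C)/C=C/C(=O)c1cc(Br)cc(OC)c1O | intermediate (not isolated)
6 | 6-bromo-8-methoxy-4H-chromen-4-one | O=c1ccoc2c(OC)cc(Br)cc12 | intermediate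
7 | 4-[(2R)-6-bromo-8-methoxy-4-oxo-3,4-dihydro-2H-chromen-2-yl]phenyl methanesulfonate | Brc1cc(OC)c2c(c1)C(=O)C[C@H](c1ccc(OS(C)(=O)=O)cc1)O2 | intermediate
8 | trimethyl orthoformate | COC(OC)OC | starting material
9 | 4-[(2R)-6-bromo-4,8-dimethoxy-2H-chromen-2-yl]phenyl methanesulfonate | Brc1cc(OC)c2c(c1)C(OC)=C[C@H](c1ccc(OS(C)(=O)=O)cc1)O2 | intermediate (not isolated)
10 | 4-{(2S,3S)-3-[acetoxy(phenyl)iodanyl]-6-bromo-4,4,8-trimethoxy-3,4-dihydro-2H-chromen-2-yl}phenyl methanesulfonate (2,3-trans) | Brc1cc(OC)c2c(c1)C(OC)(OC)[C@@H]([I](OC(C)=O)c1ccccc1)[C@H](c1ccc(OS(C)(=O)=O)cc1)O2 | intermediate (not isolated)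
11 | methyl (2R,3R)-5-bromo-7-methoxy-2-{4-[(methylsulfonyl)oxy]phenyl}-2,3-dihydro-1-benzofuran-3-carboxylate | Brc1cc(OC)c2c(c1)[C@@H](C(=O)OC)[C@H](c1ccc(OS(C)(=O)=O)cc1)O2 | intermediate
12 | (2R,3R)-5-bromo-7-methoxy-2-{4-[(methylsulfonyl)oxy]phenyl}-2,3-dihydro-1-benzofuran-3-carboxylic acid | Brc1cc(OC)c2c(c1)[C@@H](C(=O)O)[C@H](c1ccc(OS(C)(=O)=O)cc1)O2 | intermediate
13 | 1,3-dioxoisoindolin-2-yl (2R,3R)-5-bromo-7-methoxy-2-{4-[(methylsulfonyl)oxy]phenyl}-2,3-dihydro-1-benzofuran-3-carboxylate | Brc1cc(OC)c2c(c1)[C@@H](C(=O)ON1C(=O)c3ccccc3C1=O)[C@H](c1ccc(OS(C)(=O)=O)cc1)O2 | intermediate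
14 | 1-bromo-3,5-dimethoxybenzene | COc1cc(Br)cc(OC)c1 | starting material
15 | (3,5-dimethoxyphenyl)magnesium bromide | COc1cc([Mg]Br)cc(OC)c1 | intermediate (not isolated)
16 | bis(3,5-dimethoxyphenyl)zinc | COc1cc([Zn]c2cc(OC)cc(OC)c2)cc(OC)c1 | intermediate (not isolated)
17 | 4-[(2R,3R)-5-bromo-3-(3,5-dimethoxyphenyl)-7-methoxy-2,3-dihydro-1-benzofuran-2-yl]phenyl methanesulfonate | Brc1cc(OC)c2c(c1)[C@@H](c1cc(OC)cc(OC)c1)[C@H](c1ccc(OS(C)(=O)=O)cc1)O2 | intermediate
18 | 5,7-dihydroxy-4H-chromen-4-one | O=c1ccoc2cc(O)cc(O)c12 | starting material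
19 | 5-hydroxy-7-methoxy-4H-chromen-4-one | O=c1ccoc2cc(OC)cc(O)c12 | intermediate
20 | 7-methoxy-4-oxo-4H-chromen-5-yl trifluoromethanesulfonate | O=c1ccoc2cc(OC)cc(OS(=O)(=O)C(F)(F)F)c12 | intermediate
21 | (2S)-7-methoxy-2-{4-[(methylsulfonyl)oxy]phenyl}-4-oxo-3,4-dihydro-2H-chromen-5-yl trifluoromethanesulfonate | COc1cc2c(c(OS(=O)(=O)C(F)(F)F)c1)C(=O)C[C@@H](c1ccc(OS(C)(=O)=O)cc1)O2 | intermediate
22 | (2S)-4,7-dimethoxy-2-{4-[(methylsulfonyl)oxy]phenyl}-2H-chromen-5-yl trifluoromethanesulfonate | COc1cc2c(c(OS(=O)(=O)C(F)(F)F)c1)C(OC)=C[C@@H](c1ccc(OS(C)(=O)=O)cc1)O2 | intermediate (not isolated)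
23 | (2R,3R)-3-[acetoxy(phenyl)iodanyl]-4,4,7-trimethoxy-2-{4-[(methylsulfonyl)oxy]phenyl}-3,4-dihydro-2H-chromen-5-yl trifluoromethanesulfonate (2,3-trans) | COc1cc2c(c(OS(=O)(=O)C(F)(F)F)c1)C(OC)(OC)[C@H]([I](OC(C)=O)c1ccccc1)[C@@H](c1ccc(OS(C)(=O)=O)cc1)O2 | intermediate (not isolated)
24 | methyl (2S,3S)-6-methoxy-2-{4-[(methylsulfonyl)oxy]phenyl}-4-{[(trifluoromethyl)sulfonyl]oxy}-2,3-dihydro-1-benzofuran-3-carboxylate | COc1cc2c(c(OS(=O)(=O)C(F)(F)F)c1)[C@H](C(=O)OC)[C@@H](c1ccc(OS(C)(=O)=O)cc1)O2 | intermediate
25 | (2S,3S)-6-methoxy-2-{4-[(methylsulfonyl)oxy]phenyl}-4-{[(trifluoromethyl)sulfonyl]oxy}-2,3-dihydro-1-benzofuran-3-carboxylic acid | COc1cc2c(c(OS(=O)(=O)C(F)(F)F)c1)[C@H](C(=O)O)[C@@H](c1ccc(OS(C)(=O)=O)cc1)O2 | intermediate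
26 | 1,3-dioxoisoindolin-2-yl (2S,3S)-6-methoxy-2-{4-[(methylsulfonyl)oxy]phenyl}-4-{[(trifluoromethyl)sulfonyl]oxy}-2,3-dihydro-1-benzofuran-3-carboxylate | COc1cc2c(c(OS(=O)(=O)C(F)(F)F)c1)[C@H](C(=O)ON1C(=O)c3ccccc3C1=O)[C@@H](c1ccc(OS(C)(=O)=O)cc1)O2 | intermediate
27 | 4-[(2R,3R)-3-(3,5-dimethoxyphenyl)-7-methoxy-5-[(2S,3S)-6-methoxy-2-{4-[(methylsulfonyl)oxy]phenyl}-4-{[(trifluoromethyl)sulfonyl]oxy}-2,3-dihydro-1-benzofuran-3-yl]-2,3-dihydro-1-benzofuran-2-yl]phenyl methanesulfonate | COc1cc2c(c(OS(=O)(=O)C(F)(F)F)c1)[C@H](c1cc(OC)c3c(c1)[C@@H](c1cc(OC)cc(OC)c1)[C@H](c1ccc(OS(C)(=O)=O)cc1)O3)[C@@H](c1ccc(OS(C)(=O)=O)cc1)O2 | intermediate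
28 | 4-[(2R,3R)-3-(3,5-dihydroxyphenyl)-7-hydroxy-5-[(2S,3S)-6-hydroxy-2-{4-[(methylsulfonyl)oxy]phenyl}-4-{[(trifluoromethyl)sulfonyl]oxy}-2,3-dihydro-1-benzofuran-3-yl]-2,3-dihydro-1-benzofuran-2-yl]phenyl methanesulfonate | Oc1cc2c(c(OS(=O)(=O)C(F)(F)F)c1)[C@H](c1cc(O)c3c(c1)[C@@H](c1cc(O)cc(O)c1)[C@H](c1ccc(OS(C)(=O)=O)cc1)O3)[C@@H](c1ccc(OS(C)(=O)=O)cc1)O2 | intermediate
29 | tert-butyl(4-ethynylphenoxy)dimethylsilane | C#Cc1ccc(O[Si](C)(C)C(C)(C)C)cc1 | starting material
30 | 4-[(2R,3R)-5-[(2S,3S)-4-{[4-(tert-butyldimethylsilyloxy)phenyl]ethynyl}-6-hydroxy-2-{4-[(methylsulfonyl)oxy]phenyl}-2,3-dihydro-1-benzofuran-3-yl]-3-(3,5-dihydroxyphenyl)-7-hydroxy-2,3-dihydro-1-benzofuran-2-yl]phenyl methanesulfonate | Oc1cc2c(c(C#Cc3ccc(O[Si](C)(C)C(C)(C)C)cc3)c1)[C@H](c1cc(O)c3c(c1)[C@@H](c1cc(O)cc(O)c1)[C@H](c1ccc(OS(C)(=O)=O)cc1)O3)[C@@H](c1ccc(OS(C)(=O)=O)cc1)O2 | intermediate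
31 | 4-[(2R,3R)-5-[(2S,3S)-4-{(Z)-2-[4-(tert-butyldimethylsilyloxy)phenyl]ethenyl}-6-hydroxy-2-{4-[(methylsulfonyl)oxy]phenyl}-2,3-dihydro-1-benzofuran-3-yl]-3-(3,5-dihydroxyphenyl)-7-hydroxy-2,3-dihydro-1-benzofuran-2-yl]phenyl methanesulfonate | Oc1cc2c(c(/C=C\c3ccc(O[Si](C)(C)C(C)(C)C)cc3)c1)[C@H](c1cc(O)c3c(c1)[C@@H](c1cc(O)cc(O)c1)[C@H](c1ccc(OS(C)(=O)=O)cc1)O3)[C@@H](c1ccc(OS(C)(=O)=O)cc1)O2 | intermediate
32 | 4-[(Z)-2-{(2S,3S)-3-[(2R,3R)-3-(3,5-dihydroxyphenyl)-7-hydroxy-2-(4-hydroxyphenyl)-2,3-dihydro-1-benzofuran-5-yl]-6-hydroxy-2-(4-hydroxyphenyl)-2,3-dihydro-1-benzofuran-4-yl}ethenyl]phenol | Oc1ccc(/C=C\c2cc(O)cc3c2[C@H](c2cc(O)c4c(c2)[C@@H](c2cc(O)cc(O)c2)[C@H](c2ccc(O)cc2)O4)[C@@H](c2ccc(O)cc2)O3)cc1 | target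

## Step count and risks

Total: 19 steps. Longest linear sequence: 12 steps (steps 2 to 8, then 15 to 19). The other branches are steps 9 to 14 and step 1.

**Step 5 (key step).** The most likely failure is dehydrogenation of the iodane adduct (loss of the C2 hydrogen) or slow ketalisation, so that 7 is consumed without the aryl shift. Partial loss of optical purity would follow if the C2–O1 bond ionised under the acid. Fallback, the same aryl shift by a carbene path: from 7, detrifluoroacetylative diazo transfer (LiN(SiMe3)2, CF3CO2CH2CF3, THF, −78 °C; then MsN3, Et3N, MeCN) gives 4-[(2S)-6-bromo-3-diazo-8-methoxy-4-oxo-3,4-dihydro-2H-chromen-2-yl]phenyl methanesulfonate F1. Irradiation in MeOH (350 nm) brings about a Wolff rearrangement in which ring B migrates to the carbene carbon and the ketene is trapped as the methyl ester. Brief equilibration of the epimer mixture (catalytic DBU, CH2Cl2) rejoins the route at 11.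

**Step 12.** The peri triflate may slow ketal formation and lower the migratory aptitude of ring A, so that dehydrogenation competes more strongly than in step 5. Fallback, the same Wolff sequence: from 21, diazo transfer as above gives (2R)-3-diazo-7-methoxy-2-{4-[(methylsulfonyl)oxy]phenyl}-4-oxo-3,4-dihydro-2H-chromen-5-yl trifluoromethanesulfonate F2. Photolysis in MeOH and equilibration to the trans ester return to the route at 24.

**Step 15.** Oxidative addition into the electron-rich aryl bromide may be slower than reduction of the redox-active ester, so the hindered C3 radical dimerises or is reduced before it meets an aryl–nickel species. Fallback, with the aryl partner as nucleophile: from 17, magnesium insertion in the presence of LiCl and ZnCl2 (THF, rt) gives chloro[(2R,3R)-3-(3,5-dimethoxyphenyl)-7-methoxy-2-{4-[(methylsulfonyl)oxy]phenyl}-2,3-dihydro-1-benzofuran-5-yl]zinc F3. Decarboxylative Negishi-type coupling of F3 with 26 (NiCl2(dme), 4,4'-di-tert-butyl-2,2'-bipyridine, THF/DMF, rt) returns to the route at 27.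

**Step 8.** The C5' bromine may be lost by halogen–metal exchange or insertion during the coupling, or the benzylic radical may be reduced instead of arylated. Fallback, inverting the order of the two couplings: from 11, reductive coupling with 26 under the conditions of step 15 gives methyl (2R,3R)-7-methoxy-5-[(2S,3S)-6-methoxy-2-{4-[(methylsulfonyl)oxy]phenyl}-4-{[(trifluoromethyl)sulfonyl]oxy}-2,3-dihydro-1-benzofuran-3-yl]-2-{4-[(methylsulfonyl)oxy]phenyl}-2,3-dihydro-1-benzofuran-3-carboxylate F4. Hydrolysis with Me3SnOH gives the corresponding carboxylic acid F5, and esterification with N-hydroxyphthalimide gives its 1,3-dioxoisoindolin-2-yl ester F6. Decarboxylative arylation of F6 with zinc reagent 16 (NiCl2(dme)/4,4'-di-tert-butyl-2,2'-bipyridine or the iron system of step 8, no aryl bromide now being present) returns to the route at 27.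

**Step 18.** Hydrogen uptake at the alkyne, which is flanked by the C3 aryl group and surrounded by phenols, may be slow, so that forcing it leads to over-reduction or to Z-to-E isomerisation on the catalyst. Fallback, making the Z-olefin by coupling instead of reduction: from 29, rhodium-catalysed trans-hydroboration (pinacolborane, [Rh(cod)Cl]2, P(i-Pr)3, Et3N) gives tert-butyldimethyl{4-[(Z)-2-(4,4,5,5-tetramethyl-1,3,2-dioxaborolan-2-yl)ethenyl]phenoxy}silane F7. Suzuki–Miyaura coupling of F7 with triflate 28 (Pd(OAc)2, 2-dicyclohexylphosphino-2',6'-dimethoxybiphenyl, K3PO4, THF/H2O, 40 °C) proceeds with retention of olefin geometry and returns to the route at 31.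

## Further compounds

F1 | step 5 | 4-[(2S)-6-bromo-3-diazo-8-methoxy-4-oxo-3,4-dihydro-2H-chromen-2-yl]phenyl methanesulfonate | Brc1cc(OC)c2c(c1)C(=O)C(=[N+]=[N-])[C@H](c1ccc(OS(C)(=O)=O)cc1)O2
F2 | step 12 | (2R)-3-diazo-7-methoxy-2-{4-[(methylsulfonyl)oxy]phenyl}-4-oxo-3,4-dihydro-2H-chromen-5-yl trifluoromethanesulfonate | COc1cc2c(c(OS(=O)(=O)C(F)(F)F)c1)C(=O)C(=[N+]=[N-])[C@@H](c1ccc(OS(C)(=O)=O)cc1)O2
F3 | step 15 | chloro[(2R,3R)-3-(3,5-dimethoxyphenyl)-7-methoxy-2-{4-[(methylsulfonyl)oxy]phenyl}-2,3-dihydro-1-benzofuran-5-yl]zinc | Cl[Zn]c1cc(OC)c2c(c1)[C@@H](c1cc(OC)cc(OC)c1)[C@H](c1ccc(OS(C)(=O)=O)cc1)O2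
F4 | step 8 | methyl (2R,3R)-7-methoxy-5-[(2S,3S)-6-methoxy-2-{4-[(methylsulfonyl)oxy]phenyl}-4-{[(trifluoromethyl)sulfonyl]oxy}-2,3-dihydro-1-benzofuran-3-yl]-2-{4-[(methylsulfonyl)oxy]phenyl}-2,3-dihydro-1-benzofuran-3-carboxylate | COc1cc2c(c(OS(=O)(=O)C(F)(F)F)c1)[C@H](c1cc(OC)c3c(c1)[C@@H](C(=O)OC)[C@H](c1ccc(OS(C)(=O)=O)cc1)O3)[C@@H](c1ccc(OS(C)(=O)=O)cc1)O2
F5 | step 8 | (2R,3R)-7-methoxy-5-[(2S,3S)-6-methoxy-2-{4-[(methylsulfonyl)oxy]phenyl}-4-{[(trifluoromethyl)sulfonyl]oxy}-2,3-dihydro-1-benzofuran-3-yl]-2-{4-[(methylsulfonyl)oxy]phenyl}-2,3-dihydro-1-benzofuran-3-carboxylic acid | COc1cc2c(c(OS(=O)(=O)C(F)(F)F)c1)[C@H](c1cc(OC)c3c(c1)[C@@H](C(=O)O)[C@H](c1ccc(OS(C)(=O)=O)cc1)O3)[C@@H](c1ccc(OS(C)(=O)=O)cc1)O2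
F6 | step 8 | 1,3-dioxoisoindolin-2-yl (2R,3R)-7-methoxy-5-[(2S,3S)-6-methoxy-2-{4-[(methylsulfonyl)oxy]phenyl}-4-{[(trifluoromethyl)sulfonyl]oxy}-2,3-dihydro-1-benzofuran-3-yl]-2-{4-[(methylsulfonyl)oxy]phenyl}-2,3-dihydro-1-benzofuran-3-carboxylate | COc1cc2c(c(OS(=O)(=O)C(F)(F)F)c1)[C@H](c1cc(OC)c3c(c1)[C@@H](C(=O)ON1C(=O)c4ccccc4C1=O)[C@H](c1ccc(OS(C)(=O)=O)cc1)O3)[C@@H](c1ccc(OS(C)(=O)=O)cc1)O2
F7 | step 18 | tert-butyldimethyl{4-[(Z)-2-(4,4,5,5-tetramethyl-1,3,2-dioxaborolan-2-yl)ethenyl]phenoxy}silane | CC(C)(C)[Si](C)(C)Oc1ccc(/C=C\B2OC(C)(C)C(C)(C)O2)cc1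
A1 | alternative 1 | 2-[(1R,2S)-2-[2-chloro-4-methoxy-6-(methoxymethoxy)phenyl]-2-[(2R,3R)-3-(3,5-dimethoxyphenyl)-7-methoxy-2-(4-methoxyphenyl)-2,3-dihydro-1-benzofuran-5-yl]-1-(4-methoxyphenyl)ethyl]-4,4,5,5-tetramethyl-1,3,2-dioxaborolane | COCOc1cc(OC)cc(Cl)c1[C@H](c1cc(OC)c2c(c1)[C@@H](c1cc(OC)cc(OC)c1)[C@H](c1ccc(OC)cc1)O2)[C@H](c1ccc(OC)cc1)B1OC(C)(C)C(C)(C)O1
A2 | alternative 1 | 2-{(E)-2-[2-chloro-4-methoxy-6-(methoxymethoxy)phenyl]ethenyl}-4,4,5,5-tetramethyl-1,3,2-dioxaborolane | COCOc1cc(OC)cc(Cl)c1/C=C/B1OC(C)(C)C(C)(C)O1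
A3 | alternative 1 | (2R,3R)-3-(3,5-dimethoxyphenyl)-7-methoxy-2-(4-methoxyphenyl)-2,3-dihydro-1-benzofuran-5-yl trifluoromethanesulfonate | O=S(=O)(Oc1cc(OC)c2c(c1)[C@@H](c1cc(OC)cc(OC)c1)[C@H](c1ccc(OC)cc1)O2)C(F)(F)F
A4 | alternative 1 | 4-methoxyphenyllithium | [Li]c1ccc(OC)cc1
A5 | alternative 2 | (2R,3R)-5-bromo-3-(3,5-dimethoxyphenyl)-2-(4-methoxyphenyl)-2,3-dihydro-1-benzofuran-7-ol | Brc1cc(O)c2c(c1)[C@@H](c1cc(OC)cc(OC)c1)[C@H](c1ccc(OC)cc1)O2
A6 | alternative 2 | 4-bromo-2-[(1S,2R)-1-(3,5-dimethoxyphenyl)-2-(ethynyloxy)-2-(4-methoxyphenyl)ethyl]furan | Brc1coc(c1)[C@@H](c1cc(OC)cc(OC)c1)[C@H](c1ccc(OC)cc1)OC#C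
A7 | alternative 3 | tert-butyl{[(2S,3S)-4-(diethoxymethyl)-3-[(2R,3R)-3-(3,5-dimethoxyphenyl)-7-methoxy-2-(4-methoxyphenyl)-2,3-dihydro-1-benzofuran-5-yl]-2-(4-methoxyphenyl)-2,3-dihydro-1-benzofuran-6-yl]oxy}dimethylsilane | CCOC(OCC)c1cc(O[Si](C)(C)C(C)(C)C)cc2c1[C@H](c1cc(OC)c3c(c1)[C@@H](c1cc(OC)cc(OC)c1)[C@H](c1ccc(OC)cc1)O3)[C@@H](c1ccc(OC)cc1)O2
A8 | alternative 3 | tert-butyl{[3-({(1S,2S)-2-[(2R,3R)-3-(3,5-dimethoxyphenyl)-7-methoxy-2-(4-methoxyphenyl)-2,3-dihydro-1-benzofuran-5-yl]-5,5-diethoxy-1-(4-methoxyphenyl)pent-3-yn-1-yl}oxy)cyclohexa-1,3-dien-1-yl]oxy}dimethylsilane | CCOC(OCC)C#C[C@H](c1cc(OC)c2c(c1)[C@@H](c1cc(OC)cc(OC)c1)[C@H](c1ccc(OC)cc1)O2)[C@@H](c1ccc(OC)cc1)OC1=CC(O[Si](C)(C)C(C)(C)C)=CCC1
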